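Ring B is built on a preformed ring A by stitching a two-carbon unit across C5 and C8. In the key step the enolate of the C10 propanoyl group (C9 carbonyl, C8 nucleophile) adds to phenyl vinyl sulfone, and the resulting sulfonyl carbanion closes ring B by addition–elimination at C5 of a β-chloro enoate, the vinylogous form of the C19 ester. Both bonds that flank the C6–C7 ethylene unit of ring B are thus formed in one operation, and the C4=C5 enoate survives. The sulfone then unveils a dienolate for the C4 methylation, hydrogenation sets the trans ring fusion, and the C9 ketone becomes the C8=C9 alkene through an enol triflate and a B-alkyl Suzuki coupling.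

Key step: step 6

Remark: atoms carry labdane numbers (ring A = C1–C5, C10; ring B = C5–C10; C18 methyl and C19 ester on C4; C17 on C8; C20 on C10; side chain C11–C16), the target being methyl (4S,5R,10S)-15-acetoxylabda-8,13E-dien-19-oate; in step 1 the catalyst pseudoenantiomer that gives the R adduct is assumed to be identified by a short screen.

Step 1
Reactants: 1 methyl 2-methyl-3-oxopentanoate; 2 acrolein
Product: 3 methyl (2R)-2-methyl-3-oxo-2-(3-oxopropyl)pentanoate
Conditions: 9-O-(9-phenanthryl)cupreidine (10 mol %; or its cupreine-derived pseudoenantiomer), CH2Cl2, −25 °C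
Reagents that add atoms: none
Why: Bifunctional cinchona-catalysed asymmetric Michael addition of an α-substituted β-keto ester to an enal; the quinuclidine nitrogen and the 6′-OH group organise enol and acrolein by hydrogen bonding so that one enolate face is alkylated, which should set the quaternary centre (C10 of the target) as R.

Step 2
Reactants: 3 methyl (2R)-2-methyl-3-oxo-2-(3-oxopropyl)pentanoate; 4 methyl (triphenylphosphoranylidene)acetate
Product: 5 dimethyl (2E,6R)-6-methyl-6-propanoylhept-2-enedioate
Conditions: CH2Cl2, 0 °C → rt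
Reagents that add atoms: none
Why: Wittig olefination with a stabilised ylide should react only with the aldehyde (the α-quaternary ketone is inert) and bring in C4 and the C19 ester as an E-enoate whose geometry is erased in step 3.

Step 3
Reactants: 5 dimethyl (2E,6R)-6-methyl-6-propanoylhept-2-enedioate
Product: 6 dimethyl (2R)-2-methyl-2-propanoylheptanedioate
Conditions: H2 (1 atm), 10% Pd/C, EtOAc, rt
Reagents that add atoms: none
Why: Heterogeneous catalytic hydrogenation should saturate the conjugated C=C bond without touching the ketone or the esters.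

Step 4
Reactants: 6 dimethyl (2R)-2-methyl-2-propanoylheptanedioate
Product: 8 methyl (3R)-3-methyl-2-oxo-3-propanoylcyclohexane-1-carboxylate, via dilithium bis-enolate 7 (not isolated)
Conditions: LiN(i-Pr)2 (2.2 equiv), THF, −78 → 0 °C; aq. HCl
Reagents that add atoms: none
Why: Dieckmann condensation closes ring A (6-exo-trig acyl substitution at the C5 ester by the C4 ester enolate, the only enolate that can reach an ester through a six-membered transition state); double deprotonation also masks the ketone as its enolate against aldol and acyl-transfer pathways, and the product is held as its β-keto ester enolate until the quench.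

Step 5
Reactants: 8 methyl (3R)-3-methyl-2-oxo-3-propanoylcyclohexane-1-carboxylate
Product: 9 methyl (3R)-2-chloro-3-methyl-3-propanoylcyclohex-1-ene-1-carboxylate
Conditions: (COCl)2, DMF (cat.), CH2Cl2, 0 °C → 40 °C
Reagents that add atoms: oxalyl chloride, ClC(=O)C(=O)Cl
Why: Vilsmeier-type activation of the enol oxygen of the β-keto ester followed by chloride addition–elimination should give the vinylogous acid chloride, the barely enolised ethyl ketone being left alone at this temperature.

Step 6
Reactants: 9 methyl (3R)-2-chloro-3-methyl-3-propanoylcyclohex-1-ene-1-carboxylate; 10 phenyl vinyl sulfone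
Product: 13 methyl (4aS)-4a,6-dimethyl-5-oxo-8-(phenylsulfonyl)-2,3,4,4a,5,6,7,8-octahydronaphthalene-1-carboxylate, via lithium enolate 11 (not isolated), via lithiated sulfone adduct 12 (not isolated)
Conditions: LiN(SiMe3)2 (1.05 equiv), THF, −78 °C; 10 (1.0 equiv), −78 → −40 °C; LiN(SiMe3)2 (1.1 equiv), → 0 °C; aq. NH4Cl
Reagents that add atoms: none
Why: LiN(SiMe3)2 removes a C8–H of the propanoyl group (the only C–H α to a carbonyl, since C10 is quaternary), enolate 11 adds to phenyl vinyl sulfone to form C7–C8 and the α-sulfonyl carbanion 12, and C6 of 12 then attacks C5 of the β-chloro enoate, the ester enolate so formed expelling chloride to restore C4=C5 and complete the C5–C6 bond. The closest known reaction type is a Michael-initiated ring closure that ends in a nucleophilic vinylic substitution (addition–elimination on a vinylogous acid chloride), overall an anionic [4+2] annulation with the vinyl sulfone as an ethylene 1,2-dipole equivalent. Ring B is the only ring closed, in a 6-exo-trig mode with respect to the C4=C5 bond. The new centres C6 (sulfone-bearing) and C8 are not controlled and need not be, because C6 becomes sp2 in step 7 and C8 becomes sp2 in step 9, while C5 stays sp2 and the C10 centre is untouched. The step needs the enolate to react with the external acceptor and the carbanion to react at C5 only, which the substrate secures by geometry: attack of C8 on C5 or of C6 on the ketone would give a four-membered ring, and the ester carbonyl lies trans to C10 across C4=C5. The second equivalent of base keeps the sequence running because the product, deprotonated at C6, is the thermodynamic sink.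

Step 7
Reactants: 13 methyl (4aS)-4a,6-dimethyl-5-oxo-8-(phenylsulfonyl)-2,3,4,4a,5,6,7,8-octahydronaphthalene-1-carboxylate
Product: 15 methyl (1S,4aS)-1,4a,6-trimethyl-5-oxo-1,2,3,4,4a,5,6,7-octahydronaphthalene-1-carboxylate, via lithium dienolate 14 (not isolated)
Conditions: LiC10H8 (lithium naphthalenide, 2.1 equiv, from Li and naphthalene), THF, −78 °C, inverse addition; MeI (5 equiv), −78 → −20 °C
Reagents that add atoms: iodomethane, CI
Why: Reductive desulfonylation by single-electron transfer: two electrons cleave the allylic C6–S bond of the γ-sulfonyl enoate to give benzenesulfinate and the extended ester enolate 14 (the less easily reduced ketone should be spared by the stoichiometry at −78 °C), which is C-methylated at its α-carbon C4 from the α face, anti to the angular C10 methyl group, so that the new quaternary centre should be 4S (methyl α, CO2Me β) and the alkene moves to C5=C6.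

Step 8
Reactants: 15 methyl (1S,4aS)-1,4a,6-trimethyl-5-oxo-1,2,3,4,4a,5,6,7-octahydronaphthalene-1-carboxylate
Product: 16 methyl (1S,4aS,8aR)-1,4a,6-trimethyl-5-oxodecahydronaphthalene-1-carboxylate
Conditions: H2 (4 bar), 10% Pd/C, EtOAc/AcOH, rt
Reagents that add atoms: none
Why: Heterogeneous hydrogenation of the C5=C6 alkene: the β face is screened by the C10 methyl and the C4 CO2Me group, both axial, so hydrogen should be delivered to the α face and give the trans ring fusion (5R); the hindered ketone survives.

Step 9
Reactants: 16 methyl (1S,4aS,8aR)-1,4a,6-trimethyl-5-oxodecahydronaphthalene-1-carboxylate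
Product: 18 methyl (1S,4aS,8aR)-1,4a,6-trimethyl-5-{[(trifluoromethyl)sulfonyl]oxy}-1,2,3,4,4a,7,8,8a-octahydronaphthalene-1-carboxylate, via potassium enolate 17 (not isolated)
Conditions: KN(SiMe3)2 (1.2 equiv), THF, −78 °C; PhNTf2, −78 → 0 °C; aq. NH4Cl
Reagents that add atoms: N-phenylbis(trifluoromethanesulfonimide), FC(F)(F)S(=O)(=O)N(c1ccccc1)S(=O)(=O)C(F)(F)F
Why: Regiospecific enol triflate formation: the ketone can enolise only towards C8 because C10 is quaternary, and O-sulfonylation of enolate 17 should fix the tetrasubstituted C8=C9 double bond (the C4 ester has no α-hydrogen).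

Step 10
Reactants: 19 (E)-3-methylpent-2-en-4-yn-1-ol
Product: 20 (E)-3-methylpent-2-en-4-yn-1-yl acetate
Conditions: Ac2O, pyridine, DMAP (cat.), CH2Cl2, 0 °C → rt
Reagents that add atoms: acetic anhydride, CC(=O)OC(C)=O
Why: DMAP-catalysed O-acetylation of the primary allylic alcohol.

Step 11
Reactants: 20 (E)-3-methylpent-2-en-4-yn-1-yl acetate
Product: 21 (E)-3-methylpenta-2,4-dien-1-yl acetate
Conditions: H2 (1 atm, 1 equiv uptake), Pd/CaCO3–Pb(OAc)2, quinoline, hexane/EtOAc, rt
Reagents that add atoms: none
Why: Lindlar semi-hydrogenation should stop at the vinyl stage of the terminal alkyne and leave the trisubstituted E-alkene and the allylic acetate unchanged.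

Step 12
Reactants: 18 methyl (1S,4aS,8aR)-1,4a,6-trimethyl-5-{[(trifluoromethyl)sulfonyl]oxy}-1,2,3,4,4a,7,8,8a-octahydronaphthalene-1-carboxylate; 21 (E)-3-methylpenta-2,4-dien-1-yl acetate
Product: 23 methyl (1S,4aS,8aR)-5-[(3E)-5-acetoxy-3-methylpent-3-en-1-yl]-1,4a,6-trimethyl-1,2,3,4,4a,7,8,8a-octahydronaphthalene-1-carboxylate, via alkylborane 22 (not isolated)
Conditions: 21, 9-BBN (1.05 equiv), THF, 0 °C → rt; then 18, PdCl2(dppf) (10 mol %), AsPh3, Cs2CO3, DMF/THF/H2O, 50 °C
Reagents that add atoms: none
Why: Anti-Markovnikov hydroboration of the monosubstituted vinyl group by 9-BBN (the trisubstituted alkene is too hindered) gives primary alkylborane 22, and B-alkyl Suzuki–Miyaura coupling with the enol triflate should form the C9–C11 bond with retention of the C8=C9 position and of the E geometry at C13=C14.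

Compound list
1 | methyl 2-methyl-3-oxopentanoate | CCC(=O)C(C)C(=O)OC | starting material
2 | acrolein (prop-2-enal) | C=CC=O | starting material
3 | methyl (2R)-2-methyl-3-oxo-2-(3-oxopropyl)pentanoate | CCC(=O)[C@@](C)(CCC=O)C(=O)OC | intermediate
4 | methyl (triphenylphosphoranylidene)acetate | COC(=O)C=P(c1ccccc1)(c1ccccc1)c1ccccc1 | starting material
5 | dimethyl (2E,6R)-6-methyl-6-propanoylhept-2-enedioate | COC(=O)/C=C/CC[C@](C)(C(=O)CC)C(=O)OC | intermediate
6 | dimethyl (2R)-2-methyl-2-propanoylheptanedioate | COC(=O)CCCC[C@](C)(C(=O)CC)C(=O)OC | intermediate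
7 | dilithium bis-enolate of 6 (ketone enolate at C8, ester enolate at C4; formed in situ) | COC(O[Li])=CCCC[C@](C)(C(O[Li])=CC)C(=O)OC | intermediate
8 | methyl (3R)-3-methyl-2-oxo-3-propanoylcyclohexane-1-carboxylate (keto/enol forms, C1 epimers) | COC(=O)C1CCC[C@](C)(C(=O)CC)C1=O | intermediate
9 | methyl (3R)-2-chloro-3-methyl-3-propanoylcyclohex-1-ene-1-carboxylate | COC(=O)C1=C(Cl)[C@@](C)(C(=O)CC)CCC1 | intermediate
10 | phenyl vinyl sulfone | C=CS(=O)(=O)c1ccccc1 | starting material
11 | lithium enolate of 9 (formed in situ) | COC(=O)C1=C(Cl)[C@@](C)(C(O[Li])=CC)CCC1 | intermediate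
12 | methyl (3R)-2-chloro-3-[4-lithio-2-methyl-4-(phenylsulfonyl)butanoyl]-3-methylcyclohex-1-ene-1-carboxylate (formed in situ) | COC(=O)C1=C(Cl)[C@@](C)(C(=O)C(C)CC([Li])S(=O)(=O)c2ccccc2)CCC1 | intermediate
13 | methyl (4aS)-4a,6-dimethyl-5-oxo-8-(phenylsulfonyl)-2,3,4,4a,5,6,7,8-octahydronaphthalene-1-carboxylate (epimers at the sulfone- and methyl-bearing carbons) | COC(=O)C1=C2C(S(=O)(=O)c3ccccc3)CC(C)C(=O)[C@@]2(C)CCC1 | intermediate
14 | lithium dienolate of the desulfonylated ester (C19–C4–C5–C6; formed in situ) | COC(O[Li])=C1CCC[C@]2(C)C(=O)C(C)CC=C12 | intermediate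
15 | methyl (1S,4aS)-1,4a,6-trimethyl-5-oxo-1,2,3,4,4a,5,6,7-octahydronaphthalene-1-carboxylate (C6 epimers) | COC(=O)[C@@]1(C)CCC[C@]2(C)C(=O)C(C)CC=C12 | intermediate
16 | methyl (1S,4aS,8aR)-1,4a,6-trimethyl-5-oxodecahydronaphthalene-1-carboxylate (C6 epimers) | COC(=O)[C@@]1(C)CCC[C@]2(C)C(=O)C(C)CC[C@@H]12 | intermediate
17 | potassium enolate of 16 (formed in situ) | COC(=O)[C@@]1(C)CCC[C@]2(C)C(O[K])=C(C)CC[C@@H]12 | intermediate
18 | methyl (1S,4aS,8aR)-1,4a,6-trimethyl-5-{[(trifluoromethyl)sulfonyl]oxy}-1,2,3,4,4a,7,8,8a-octahydronaphthalene-1-carboxylate | COC(=O)[C@@]1(C)CCC[C@]2(C)C(OS(=O)(=O)C(F)(F)F)=C(C)CC[C@@H]12 | intermediate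
19 | (E)-3-methylpent-2-en-4-yn-1-ol | OC/C=C(C)/C#C | starting material
20 | (E)-3-methylpent-2-en-4-yn-1-yl acetate | CC(=O)OC/C=C(C)/C#C | intermediate
21 | (E)-3-methylpenta-2,4-dien-1-yl acetate | CC(=O)OC/C=C(C)/C=C | intermediate
22 | (E)-5-(9-borabicyclo[3.3.1]nonan-9-yl)-3-methylpent-2-en-1-yl acetate (formed in situ) | CC(=O)OC/C=C(C)/CCB1C2CCCC1CCC2 | intermediate
23 | methyl (1S,4aS,8aR)-5-[(3E)-5-acetoxy-3-methylpent-3-en-1-yl]-1,4a,6-trimethyl-1,2,3,4,4a,7,8,8a-octahydronaphthalene-1-carboxylate (CNP0206695.1) | COC(=O)[C@@]1(C)CCC[C@]2(C)C(CC/C(C)=C/COC(C)=O)=C(C)CC[C@@H]12 | target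

Total step count: 12. Longest linear sequence: 10 (steps 1–9 and 12; steps 10–11 prepare the side chain).

Steps most likely to fail

Step 6. Proton transfer from the ketone α-position could quench the sulfonyl carbanion before it cyclises, or the enolate could be alkylated twice by the vinyl sulfone. The fallback sets out from 9 and closes ring B in two known operations. Suzuki–Miyaura vinylation (K[CH2=CHBF3], PdCl2(dppf), Cs2CO3, THF/H2O) should give the dienoate methyl (3S)-2-ethenyl-3-methyl-3-propanoylcyclohex-1-ene-1-carboxylate F1. KOtBu (0.2 equiv) in THF should then trigger an intramolecular 1,6-conjugate addition of the C8 enolate to the terminal vinyl carbon (6-endo-trig) and, after equilibration to the conjugated isomer, give methyl (4aS)-4a,6-dimethyl-5-oxo-2,3,4,4a,5,6,7,8-octahydronaphthalene-1-carboxylate F2. Birch reductive methylation (Li, NH3/THF, t-BuOH, −78 °C; then MeI) should protonate C5 and methylate C4 from the α face and reduce the ketone, giving methyl (1S,4aS,8aR)-5-hydroxy-1,4a,6-trimethyldecahydronaphthalene-1-carboxylate F3. Dess–Martin oxidation of F3 comes back to the route at 16.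

Step 7. The ketone could be reduced competitively, or proton exchange between the dienolate and unreacted sulfone could stall the reduction. The fallback sets out from 13 and accepts the ketone reduction: 13 is added to excess Li in NH3/THF containing t-BuOH (2 equiv) at −78 °C, which cleaves the sulfone to the same dienolate while the ketone goes to the alkoxide, and MeI should then give methyl (1S,4aS)-5-hydroxy-1,4a,6-trimethyl-1,2,3,4,4a,5,6,7-octahydronaphthalene-1-carboxylate F4. Dess–Martin oxidation of F4 comes back to the route at 15.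

Step 12. Oxidative addition and transmetalation at the hindered tetrasubstituted triflate may be too slow for an sp3 partner (protodetriflation, β-hydride elimination), and palladium may ionise the allylic acetate. The fallback sets out from 18 and moves the sp3–sp2 coupling to the unhindered C12–C13 bond. Stille coupling with tributyl(vinyl)stannane (Pd(PPh3)4, LiCl, THF, reflux) should give methyl (1S,4aS,8aR)-5-ethenyl-1,4a,6-trimethyl-1,2,3,4,4a,7,8,8a-octahydronaphthalene-1-carboxylate F5, whose vinyl group is hydroborated with 9-BBN to methyl (1S,4aS,8aR)-5-[2-(9-borabicyclo[3.3.1]nonan-9-yl)ethyl]-1,4a,6-trimethyl-1,2,3,4,4a,7,8,8a-octahydronaphthalene-1-carboxylate F6. Separately, but-2-yn-1-ol is converted by syn-hydrozirconation–iodination (Cp2Zr(H)Cl; I2) into (E)-3-iodobut-2-en-1-ol F7 and acetylated to (E)-3-iodobut-2-en-1-yl acetate F8. B-alkyl Suzuki coupling of F6 with F8 (PdCl2(dppf), Cs2CO3, DMF/H2O) comes back to the route at 23.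

Further compounds
F1 | step 6 | methyl (3S)-2-ethenyl-3-methyl-3-propanoylcyclohex-1-ene-1-carboxylate | COC(=O)C1=C(C=C)[C@@](C)(C(=O)CC)CCC1
F2 | step 6 | methyl (4aS)-4a,6-dimethyl-5-oxo-2,3,4,4a,5,6,7,8-octahydronaphthalene-1-carboxylate | COC(=O)C1=C2CCC(C)C(=O)[C@@]2(C)CCC1
F3 | step 6 | methyl (1S,4aS,8aR)-5-hydroxy-1,4a,6-trimethyldecahydronaphthalene-1-carboxylate | COC(=O)[C@@]1(C)CCC[C@]2(C)C(O)C(C)CC[C@@H]12
F4 | step 7 | methyl (1S,4aS)-5-hydroxy-1,4a,6-trimethyl-1,2,3,4,4a,5,6,7-octahydronaphthalene-1-carboxylate | COC(=O)[C@@]1(C)CCC[C@]2(C)C(O)C(C)CC=C12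
F5 | step 12 | methyl (1S,4aS,8aR)-5-ethenyl-1,4a,6-trimethyl-1,2,3,4,4a,7,8,8a-octahydronaphthalene-1-carboxylate | COC(=O)[C@@]1(C)CCC[C@]2(C)C(C=C)=C(C)CC[C@@H]12
F6 | step 12 | methyl (1S,4aS,8aR)-5-[2-(9-borabicyclo[3.3.1]nonan-9-yl)ethyl]-1,4a,6-trimethyl-1,2,3,4,4a,7,8,8a-octahydronaphthalene-1-carboxylate | COC(=O)[C@@]1(C)CCC[C@]2(C)C(CCB3C4CCCC3CCC4)=C(C)CC[C@@H]12
F7 | step 12 | (E)-3-iodobut-2-en-1-ol | OC/C=C(C)/I
F8 | step 12 | (E)-3-iodobut-2-en-1-yl acetate | CC(=O)OC/C=C(C)/I
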